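1. From 20.0 h to 40.0 h the red flask's J falls evenly, by 0.0492 h⁻¹ and then 0.0487 h⁻¹, and G keeps step with it. The rule of thumb at the bench is to read that fall once and run it forward. Over those readings it comes to 0.0489 h⁻¹: this is the tail rate, the logarithmic fall of J per hour once G keeps step with J, a pseudo-first-order constant as read. G stands at 0.612 of J over the same readings.

| flask | J | D | remark | time |
|---|---|---|---|---|
| red | 0.20 M | 120 mM (held) | the very flask that is asked about, followed so far |  |
| flask | 0.20 M | 120 mM (held) |  | 15 d |

red run (percent of the J charged)

| time / h | G / % | J / % |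
|---|---|---|
| 8.00 | 13.9 | 38.2 |
| 15.0 | 12.2 | 22.1 |
| 20.0 | 9.3 | 15.7 |
| 30.0 | 6.6 | 9.6 |
| 40.0 | 3.2 | 5.9 |

(scatter of a reading: 0.3 percentage points)

- at the start none of D is in solution

- the best time, 15 d at the latest, for G
- the amount of G, in percent of the J charged, at that time
- the first time at which G reaches 7.0%, in the same percent, in d

2. The border of the rule is that ratio. At 8.00 h the red flask's G over J is 0.364, less than the tail value, so that reading lies outside the tail; at 15.0 h it is already 0.552.

3. Run back to the start, the tail holds 41.8% of the charge. The rest of J must fall faster, and its excess at 8.00 h gives 0.221 h⁻¹, above the tail rate.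

4. Two such rates put the peak of G at 0.365 d, 0.760 h after the reading of 13.9%, so the height is taken as about that reading. With D treated as dissolved from the start, G rises at first by 0.0439 h⁻¹ of the charge, and with the bend of the curve it reaches the level at 0.0806 d; any lag comes on top.

5. The forecast gives 0.36 d, 14.5% and 0.11 d, holding that “nothing suggests it recovers later”, and its time for the level is later than this reckoning's.

The flask gives 0.367 d, 14.0% and 0.0889 d.

    D ⇌ Q, rate k1*(csat - [Q]) (kL = 3.40 h⁻¹)
    J + Q ⇌ G (K = 3.40 M⁻¹, k = 0.440 M⁻¹ h⁻¹)
    J → E (k = 0.0810 h⁻¹)
    Q → L (k = 0.100 h⁻¹)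
    2 J → Z (k = 0.0600 M⁻¹ h⁻¹)

Taken back from the last reading, inside the span it was read on, the tail rate gives the red flask at 1.50 d J 7.18% and, through the tail ratio, G 4.39%; that flask holds J 6.99% and G 4.53%. The neighbouring flask, left until 4.0 d with the same charges, lies beyond the last reading, so there the same rate is run forward: J 0.381% and G 0.233%. That neighbour holds J 0.358% and G 0.229%.

The numbers in the tables were computed with constants of no real substance; the scatter is artificial.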